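## Retrosynthetic overview

1. The spiro γ-lactone is closed last from a C16 acid and the C15 hydroxyl. The tetrahydrofuran (C9–O–C13) comes from 5-exo opening, with inversion, of an enantiopure C13–C16 epoxide by the C9 hydroxyl. The C9 carbinol comes from the C9 ketone and a C11–C16 alkyllithium whose C13 is set by Sharpless epoxidation.
2. The strategy rests on ring B (C5–C10): its oxygenated carbons C6 (carbinol) and C9 (spiro ether carbon) are 1,4-related, a dissonant pattern. The C8–C9 bond is therefore made by a carbene-catalysed Stetter reaction of a C10 aldehyde (C9) onto C8 of a C5 crotonyl ketone, which closes ring B as the 6,9-dione.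
3. The Stetter precursor comes from a bis-lactone on ring A (19,20-δ-lactone and 6,9-γ-lactone) by (E)-propenyllithium addition and oxidation. The bis-lactone comes from a Tollens bis-hydroxymethylation at C10, after which the axial C19 carboxyl selects the cis hydroxymethyl as C20.
4. Ring A with C4 and C5 comes from an ester-tethered intramolecular Diels–Alder reaction of citraconic anhydride with (E)-penta-2,4-dien-1-ol. The racemate is resolved as amide diastereomers when the lactone is opened.
5. Order of ring formation: ring A, 19,20-lactone bridge, ring B, tetrahydrofuran, γ-lactone.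

Key step: step 10

Remarks on the chemistry:
- Labdane numbering (C1–C20) is used for the carbons of all intermediates.
- Compounds 4–6 are racemic; their SMILES show the enantiomer that is carried on. The absolute configuration is fixed in step 4, where the amide diastereomer derived from the other enantiomer of 6 is separated and discarded.
- (S)-2-(Methoxymethyl)pyrrolidine, diethyl (2-oxooxolan-3-yl)phosphonate and (tert-butyldiphenylsilyloxy)acetaldehyde are taken as commercial.

## Route

Step 1
Reactants: 1 citraconic anhydride; 2 (E)-penta-2,4-dien-1-ol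
Product: 4 rac-(3aR*,4S*,7aR*)-4-methyl-3-oxo-1,3,3a,4,5,7a-hexahydro-2-benzofuran-4-carboxylic acid (cis-fused lactone acid), via dienyl hydrogen citraconate 3 (not isolated)
Conditions: PhMe, BHT (cat.), 60 °C then 110 °C (sealed tube); crystallization
Reagents that add atoms: none
Why: Alcoholysis of the anhydride at its less hindered carbonyl (on the CH carbon) gives the half ester, whose ester tether forces the intramolecular Diels–Alder reaction to join C10 to C5 and C3 to C4 (a regiochemistry that an intermolecular reaction of citraconic anhydride would not secure), while the Z dienophile places the C19 carboxyl cis to the C6 carbonyl and the endo mode expected for maleate-type half esters should give the cis-fused lactone, whose C10 configuration is erased in step 6.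

Step 2
Reactants: 4 rac-hexahydro lactone acid
Product: 5 rac-(3aR*,4S*,7aR*)-4-methyl-3-oxooctahydro-2-benzofuran-4-carboxylic acid
Conditions: H2 (1 atm), Pd/C (10 wt %), EtOAc, rt
Reagents that add atoms: none
Why: Catalytic hydrogenation of the disubstituted ring alkene creates no stereocentre and removes the β,γ-unsaturation before C10 is enolized in step 6.

Step 3
Reactants: 5 rac-octahydro lactone acid
Product: 6 rac-methyl (3aR*,4S*,7aR*)-4-methyl-3-oxooctahydro-2-benzofuran-4-carboxylate
Conditions: MeI, K2CO3, DMF, rt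
Reagents that add atoms: iodomethane, CI
Why: SN2 alkylation of the carboxylate masks the C19 acid for the aluminium amide of step 4 without touching the lactone.

Step 4
Reactants: 6 rac-lactone methyl ester
Product: 7 methyl (1S,2R,3R)-3-(hydroxymethyl)-2-{[(2S)-2-(methoxymethyl)pyrrolidin-1-yl]carbonyl}-1-methylcyclohexane-1-carboxylate
Conditions: (S)-2-(methoxymethyl)pyrrolidine (1.5 equiv), AlMe3 (1.5 equiv), PhMe, 0 → 50 °C; aq. potassium sodium tartrate; chromatography
Reagents that add atoms: (S)-2-(methoxymethyl)pyrrolidine, COC[C@@H]1CCCN1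
Why: Aluminium amide aminolysis of the γ-lactone (Weinreb-type) spares the α-quaternary methyl ester and frees the C9 hydroxyl; because the amine is a single enantiomer, the racemate becomes two hydroxy amide diastereomers that should be separable, and removing the (1R,2S,3S) diastereomer from the other enantiomer of 6 by chromatography fixes the absolute configuration at C4 and C5.

Step 5
Reactants: 7 hydroxy amide
Product: 8 methyl (1S,2R,3R)-3-formyl-2-{[(2S)-2-(methoxymethyl)pyrrolidin-1-yl]carbonyl}-1-methylcyclohexane-1-carboxylate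
Conditions: Dess–Martin periodinane, NaHCO3, CH2Cl2, 0 °C → rt
Reagents that add atoms: none
Why: Dess–Martin oxidation of the primary alcohol stops at the aldehyde, the tertiary amide cannot close onto it, and epimerization at C10 is without consequence.

Step 6
Reactants: 8 aldehyde
Product: 10 (1S,5R,9R)-5-(hydroxymethyl)-9-{[(2S)-2-(methoxymethyl)pyrrolidin-1-yl]carbonyl}-1-methyl-3-oxabicyclo[3.3.1]nonan-2-one, via diol ester 9 (not isolated)
Conditions: 37% aq. HCHO (6 equiv), KOH (3 equiv), MeOH/H2O, 0 → 50 °C; then 2 M HCl to pH 2, rt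
Reagents that add atoms: formaldehyde, C=O
Why: The Tollens reaction (aldol addition of formaldehyde at C10, then crossed Cannizzaro reduction) makes C10 a gem-bis(hydroxymethyl) carbon, so no facial selectivity is needed there, and only the hydroxymethyl cis to the axial C19 ester can lactonize, which defines C10 (the lactone carbon becomes C20, the free arm C9).

Step 7
Reactants: 10 δ-lactone hydroxy amide
Product: 11 bis-lactone of ring A (4S,5R,10R): 19,20-δ-lactone bridging C4 and C10, and trans-fused γ-lactone C6(=O)–O–C9H2 across C5–C10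
Conditions: TsOH·H2O (1.5 equiv), PhMe, 100 °C
Reagents that add atoms: none
Why: Acid-promoted N→O acyl transfer (lactonization of a γ-hydroxy amide) joins the equatorial C9 hydroxymethyl to C6, releases the chiral amine as its salt and leaves C6 as an activated acyl group with C9 masked.

Step 8
Reactants: 11 bis-lactone; 12 (E)-1-bromoprop-1-ene
Product: 14 (1S,5R,9R)-9-[(2E)-but-2-enoyl]-5-(hydroxymethyl)-1-methyl-3-oxabicyclo[3.3.1]nonan-2-one, via (E)-prop-1-enyllithium 13 (not isolated)
Conditions: 12, t-BuLi (2.0 equiv), Et2O, −78 °C; then 11 (1.1 equiv of 13 per 11), THF, −78 °C; aq. NH4Cl at −78 °C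
Reagents that add atoms: none
Why: Bromine–lithium exchange keeps the E geometry and the alkenyllithium adds once to a lactone (the lithium hemiketal persists at −78 °C and gives the ketone on work-up), the γ-lactone carbonyl on the tertiary C5 being attacked in preference to the δ-lactone carbonyl on the quaternary C4.

Step 9
Reactants: 14 hydroxy enone
Product: 15 (1S,5S,9R)-9-[(2E)-but-2-enoyl]-1-methyl-2-oxo-3-oxabicyclo[3.3.1]nonane-5-carbaldehyde (Stetter precursor)
Conditions: Dess–Martin periodinane, NaHCO3, CH2Cl2, 0 °C → rt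
Reagents that add atoms: none
Why: Dess–Martin oxidation of the neopentyl primary alcohol gives the C10 aldehyde without touching the enone.

Step 10
Reactants: 15 keto aldehyde
Product: 16 tricyclic 6,9-diketo 19,20-lactone (4S,5R,8R,10S), trans-fused rings A and B, 8α-methyl
Conditions: cis-2-(pentafluorophenyl)-5a,10b-dihydro-4H,6H-indeno[2,1-b][1,2,4]triazolo[4,3-d][1,4]oxazin-2-ium tetrafluoroborate (20 mol %) as the single enantiomer matched to 15, KN(SiMe3)2 (18 mol %), PhMe, 23 → 60 °C; then DBU (20 mol %), rt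
Reagents that add atoms: none
Why: The carbene adds to the C9 aldehyde and proton transfer gives the Breslow intermediate, whose nucleophilic C9 adds to C8 of the E-enone before proton transfer and loss of the carbene leave the 1,4-diketone (intramolecular Stetter reaction, known for aliphatic aldehydes tethered to enones). Ring B closes in the 6-endo-trig mode, the enone carbonyl C6 lying inside the new ring, from C9 and C6 arms held trans-diequatorial on the locked chair of ring A, so the trans-decalin should result. The new stereocentre C8 is set by a chair transition state with the methyl group equatorial, supported by the chiral carbene, and because it is α to the C9 ketone the DBU treatment corrects any axial epimer to the equatorial 8α-methyl compound. The step needs 1,4-addition in preference to benzoin and aldol paths: the aldehyde has no α-hydrogen, its neopentyl position disfavours bimolecular benzoin coupling, and the acceptor is held next to it. C5 lies between two quaternary carbons and is not expected to epimerize under the weak base used.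

Step 11
Reactants: 16 diketone
Product: 17 6β-hydroxy-9-keto 19,20-lactone (4S,5R,6R,8R,10S)
Conditions: NaBH4 (1 equiv), MeOH/CH2Cl2, −40 °C; pH 7 buffer at −40 °C
Reagents that add atoms: none
Why: Borohydride reduces the less substituted C6 ketone (C9 is flanked by the quaternary C10 and by C8) from the α face, the β face being covered by the axial C20 and the lactone bridge, to give the axial 6β-alcohol, and the cold neutral quench avoids transfer of the C19 acyl group from O20 to the new oxygen.

Step 12
Reactants: 17 6β-alcohol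
Product: 18 6β-(tert-butyldimethylsilyloxy)-9-keto 19,20-lactone
Conditions: TBSOTf, 2,6-lutidine, CH2Cl2, −20 → 0 °C
Reagents that add atoms: tert-butyldimethylsilyl trifluoromethanesulfonate, CC(C)(C)[Si](C)(C)OS(=O)(=O)C(F)(F)F
Why: Silyl triflate silylation protects the hindered axial alcohol without forming an alkoxide next to the C19 lactone.

Step 13
Reactants: 19 diethyl (2-oxooxolan-3-yl)phosphonate; 20 (tert-butyldiphenylsilyloxy)acetaldehyde
Product: 21 (3E)-3-{2-[(tert-butyldiphenylsilyl)oxy]ethylidene}oxolan-2-one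
Conditions: NaH, THF, 0 °C → rt; chromatography
Reagents that add atoms: none
Why: Horner–Wadsworth–Emmons olefination with the α-phosphono lactone should give mainly the E alkylidene lactone (aldehyde substituent trans to the lactone carbonyl), the minor Z isomer being removed.

Step 14
Reactants: 21 alkylidene lactone
Product: 22 (2E)-2-{2-[(tert-butyldiphenylsilyl)oxy]ethylidene}butane-1,4-diol
Conditions: i-Bu2AlH (4 equiv), CH2Cl2, −78 → 0 °C; aq. potassium sodium tartrate
Reagents that add atoms: none
Why: 1,2-Reduction of the unsaturated lactone gives the allylic C16 alcohol and frees the C11 hydroxyl without touching the alkene or the silyl ether.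

Step 15
Reactants: 22 allylic diol
Product: 23 2-[(2S,3S)-3-{[(tert-butyldiphenylsilyl)oxy]methyl}-2-(hydroxymethyl)oxiran-2-yl]ethan-1-ol
Conditions: Ti(OiPr)4 (10 mol %), L-(+)-diethyl tartrate (12 mol %), t-BuOOH, 4 Å molecular sieves, CH2Cl2, −20 °C
Reagents that add atoms: tert-butyl hydroperoxide, CC(C)(C)OO
Why: Sharpless asymmetric epoxidation directed by the allylic C16 hydroxyl of this E-2,3-disubstituted allylic alcohol should deliver oxygen, with the L-(+)-tartrate, to the face that gives the (2S,3S)-epoxide, which sets C13 (the remote C11 hydroxyl is a spectator).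

Step 16
Reactants: 23 epoxy diol
Product: 24 (2R)-2-{2-[(tert-butyldiphenylsilyl)oxy]ethyl}butane-1,2,4-triol
Conditions: LiAlH4, THF, 0 °C → rt
Reagents that add atoms: none
Why: Hydride opens the epoxide by SN2 attack at the secondary C14 and not at the quaternary C13, so the C13–O bond and its configuration are kept.

Step 17
Reactants: 24 triol
Product: 25 2-[(4R)-4-{2-[(tert-butyldiphenylsilyl)oxy]ethyl}-2,2-dimethyl-1,3-dioxolan-4-yl]ethan-1-ol
Conditions: 2,2-dimethoxypropane, PPTS (cat.), acetone, rt
Reagents that add atoms: 2,2-dimethoxypropane, COC(C)(C)OC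
Why: Under equilibrating acetalization the five-membered acetonide of the C13/C16 1,2-diol is favoured over the six-membered alternative, which leaves the C11 hydroxyl free.

Step 18
Reactants: 25 acetonide alcohol
Product: 26 tert-butyl{2-[(4S)-4-(2-iodoethyl)-2,2-dimethyl-1,3-dioxolan-4-yl]ethoxy}diphenylsilane
Conditions: I2, PPh3, imidazole, CH2Cl2, 0 °C
Reagents that add atoms: iodine, II
Why: Appel-type iodination converts the primary alcohol into the iodide needed for lithium exchange (the descriptor changes only through priorities).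

Step 19
Reactants: 18 silyl-protected keto lactone; 26 iodide
Product: 28 9α-hydroxy adduct (4S,5R,6R,8R,9R,10S,13R) carrying at C9 the 2-[(4R)-4-{2-[(tert-butyldiphenylsilyl)oxy]ethyl}-2,2-dimethyl-1,3-dioxolan-4-yl]ethyl chain, via alkyllithium 27 (not isolated)
Conditions: 26 (1.5 equiv), t-BuLi (3.0 equiv), Et2O/pentane, −78 °C; then 18, THF, −78 → −40 °C; aq. NH4Cl
Reagents that add atoms: none
Why: 1,2-Addition of a primary alkyllithium to the ketone, which is more electrophilic than the α-quaternary lactone, should occur from the β face (equatorial approach) because axial approach from the α face meets the syn-axial hydrogens at C1, C5 and C7, as in additions of alkyllithiums to 8-methyl-9-oxo decalins of the labdane series, giving the axial 9α-hydroxyl and the equatorial C11 chain.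

Step 20
Reactants: 28 acetonide adduct
Product: 29 9α,13,16-triol (13R) with 6β-OTBS and 15-OTBDPS groups
Conditions: AcOH/H2O/THF (3:1:1), 45 °C
Reagents that add atoms: none
Why: Acid hydrolysis of the acetonide frees the C13/C16 diol while the hindered secondary TBS ether and the TBDPS ether survive.

Step 21
Reactants: 29 triol
Product: 31 (13R)-13,16-epoxide with free 9α-hydroxyl, via tosylate 30 (not isolated)
Conditions: TsCl (1.2 equiv), Et3N, DMAP (cat.), CH2Cl2, 0 °C; then NaH, THF, 0 °C
Reagents that add atoms: none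
Why: Only the primary C16 hydroxyl is sulfonylated in the presence of two tertiary alcohols, and the neighbouring C13 alkoxide then closes the epoxide (3-exo-tet) with retention at C13.

Step 22
Reactants: 31 epoxy alcohol
Product: 32 9α,13-epoxy-16-ol (13S) with 6β-OTBS and 15-OTBDPS groups
Conditions: camphorsulfonic acid (10 mol %), CH2Cl2, 0 °C
Reagents that add atoms: none
Why: Acid-catalysed 5-exo opening of the 2,2-disubstituted epoxide by the C9 hydroxyl at the tertiary C13 proceeds with inversion, which forms the spiro tetrahydrofuran and transfers the epoxide configuration to C13 (S).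

Step 23
Reactants: 32 primary alcohol
Product: 33 9α,13-epoxy-16-oic acid (13S)
Conditions: TEMPO (20 mol %), PhI(OAc)2 (2.5 equiv), MeCN/H2O (1:1), rt
Reagents that add atoms: water, O
Why: Nitroxyl-catalysed oxidation takes the neopentyl primary alcohol through the aldehyde hydrate to the acid, and C13 carries no hydrogen and cannot epimerize.

Step 24
Reactants: 33 silyl-protected acid
Product: 35 CNP0393616.1 (4S,5R,6R,8R,9R,10S,13S), via dihydroxy acid 34 (not isolated)
Conditions: 48% aq. HF, MeCN, 0 °C → rt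
Reagents that add atoms: none
Why: Acidic fluoride cleaves both silyl ethers, the C15 hydroxyl closes the γ-lactone onto the C16 acid under the same conditions, and no alkoxide is present that could move the C19 acyl group to the 6β-oxygen.

## Compound list

1 | citraconic anhydride | CC1=CC(=O)OC1=O | starting material
2 | (E)-penta-2,4-dien-1-ol | OC/C=C/C=C | starting material
3 | (2Z)-2-methyl-4-oxo-4-[(2E)-penta-2,4-dien-1-yloxy]but-2-enoic acid | C=C/C=C/COC(=O)/C=C(/C)C(=O)O | intermediate
4 | rac-(3aR*,4S*,7aR*)-4-methyl-3-oxo-1,3,3a,4,5,7a-hexahydro-2-benzofuran-4-carboxylic acid | O=C1OC[C@@H]2C=CC[C@](C)(C(=O)O)[C@H]12 | intermediate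
5 | rac-(3aR*,4S*,7aR*)-4-methyl-3-oxooctahydro-2-benzofuran-4-carboxylic acid | O=C1OC[C@@H]2CCC[C@](C)(C(=O)O)[C@H]12 | intermediate
6 | rac-methyl (3aR*,4S*,7aR*)-4-methyl-3-oxooctahydro-2-benzofuran-4-carboxylate | O=C1OC[C@@H]2CCC[C@](C)(C(=O)OC)[C@H]12 | intermediate
7 | methyl (1S,2R,3R)-3-(hydroxymethyl)-2-{[(2S)-2-(methoxymethyl)pyrrolidin-1-yl]carbonyl}-1-methylcyclohexane-1-carboxylate | COC[C@@H]1CCCN1C(=O)[C@@H]2[C@H](CO)CCC[C@]2(C)C(=O)OC | intermediate
8 | methyl (1S,2R,3R)-3-formyl-2-{[(2S)-2-(methoxymethyl)pyrrolidin-1-yl]carbonyl}-1-methylcyclohexane-1-carboxylate | COC[C@@H]1CCCN1C(=O)[C@@H]2[C@H](C=O)CCC[C@]2(C)C(=O)OC | intermediate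
9 | methyl (1S,2R)-3,3-bis(hydroxymethyl)-2-{[(2S)-2-(methoxymethyl)pyrrolidin-1-yl]carbonyl}-1-methylcyclohexane-1-carboxylate | COC[C@@H]1CCCN1C(=O)[C@@H]2C(CO)(CO)CCC[C@]2(C)C(=O)OC | intermediate
10 | (1S,5R,9R)-5-(hydroxymethyl)-9-{[(2S)-2-(methoxymethyl)pyrrolidin-1-yl]carbonyl}-1-methyl-3-oxabicyclo[3.3.1]nonan-2-one | COC[C@@H]1CCCN1C(=O)[C@@H]2[C@@]3(CO)CCC[C@]2(C)C(=O)OC3 | intermediate
11 | ring A bis-lactone (4S,5R,10R): 19,20-δ-lactone and trans-fused 6,9-γ-lactone | O=C1OC[C@@]2(CCC[C@]3(C)C(=O)OC2)[C@@H]13 | intermediate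
12 | (E)-1-bromoprop-1-ene | C/C=C/Br | starting material
13 | (E)-prop-1-enyllithium | C/C=C/[Li] | intermediate
14 | (1S,5R,9R)-9-[(2E)-but-2-enoyl]-5-(hydroxymethyl)-1-methyl-3-oxabicyclo[3.3.1]nonan-2-one | C/C=C/C(=O)[C@@H]1[C@@]2(CO)CCC[C@]1(C)C(=O)OC2 | intermediate
15 | (1S,5S,9R)-9-[(2E)-but-2-enoyl]-1-methyl-2-oxo-3-oxabicyclo[3.3.1]nonane-5-carbaldehyde | C/C=C/C(=O)[C@@H]1[C@@]2(C=O)CCC[C@]1(C)C(=O)OC2 | intermediate
16 | tricyclic 6,9-diketo 19,20-lactone (4S,5R,8R,10S) | C[C@@H]1CC(=O)[C@@H]2[C@]3(CCC[C@]2(C)C(=O)OC3)C1=O | intermediate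
17 | 6β-hydroxy-9-keto 19,20-lactone (4S,5R,6R,8R,10S) | C[C@@H]1C[C@@H](O)[C@@H]2[C@]3(CCC[C@]2(C)C(=O)OC3)C1=O | intermediate
18 | 6β-(tert-butyldimethylsilyloxy)-9-keto 19,20-lactone | C[C@@H]1C[C@@H](O[Si](C)(C)C(C)(C)C)[C@@H]2[C@]3(CCC[C@]2(C)C(=O)OC3)C1=O | intermediate
19 | diethyl (2-oxooxolan-3-yl)phosphonate | CCOP(=O)(OCC)C1CCOC1=O | starting material
20 | (tert-butyldiphenylsilyloxy)acetaldehyde | O=CCO[Si](c1ccccc1)(c1ccccc1)C(C)(C)C | starting material
21 | (3E)-3-{2-[(tert-butyldiphenylsilyl)oxy]ethylidene}oxolan-2-one | O=C1OCC/C1=C\CO[Si](c2ccccc2)(c3ccccc3)C(C)(C)C | intermediate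
22 | (2E)-2-{2-[(tert-butyldiphenylsilyl)oxy]ethylidene}butane-1,4-diol | OCC/C(CO)=C\CO[Si](c1ccccc1)(c2ccccc2)C(C)(C)C | intermediate
23 | 2-[(2S,3S)-3-{[(tert-butyldiphenylsilyl)oxy]methyl}-2-(hydroxymethyl)oxiran-2-yl]ethan-1-ol | OCC[C@@]1(CO)O[C@H]1CO[Si](c2ccccc2)(c3ccccc3)C(C)(C)C | intermediate
24 | (2R)-2-{2-[(tert-butyldiphenylsilyl)oxy]ethyl}butane-1,2,4-triol | OCC[C@](CO)(CCO[Si](c1ccccc1)(c2ccccc2)C(C)(C)C)O | intermediate
25 | 2-[(4R)-4-{2-[(tert-butyldiphenylsilyl)oxy]ethyl}-2,2-dimethyl-1,3-dioxolan-4-yl]ethan-1-ol | OCC[C@@]1(CCO[Si](c2ccccc2)(c3ccccc3)C(C)(C)C)COC(C)(C)O1 | intermediate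
26 | tert-butyl{2-[(4S)-4-(2-iodoethyl)-2,2-dimethyl-1,3-dioxolan-4-yl]ethoxy}diphenylsilane | ICC[C@@]1(CCO[Si](c2ccccc2)(c3ccccc3)C(C)(C)C)COC(C)(C)O1 | intermediate
27 | {2-[(4R)-4-{2-[(tert-butyldiphenylsilyl)oxy]ethyl}-2,2-dimethyl-1,3-dioxolan-4-yl]ethyl}lithium | [Li]CC[C@@]1(CCO[Si](c2ccccc2)(c3ccccc3)C(C)(C)C)COC(C)(C)O1 | intermediate
28 | 9α-hydroxy adduct (4S,5R,6R,8R,9R,10S,13R): 6β-OTBS, 19,20-lactone, C13/C16 acetonide, 15-OTBDPS | C[C@@H]1C[C@@H](O[Si](C)(C)C(C)(C)C)[C@@H]2[C@]3(CCC[C@]2(C)C(=O)OC3)[C@@]1(O)CC[C@@]4(CCO[Si](c5ccccc5)(c6ccccc6)C(C)(C)C)COC(C)(C)O4 | intermediate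
29 | 9α,13,16-triol (13R): 6β-OTBS, 19,20-lactone, 15-OTBDPS | C[C@@H]1C[C@@H](O[Si](C)(C)C(C)(C)C)[C@@H]2[C@]3(CCC[C@]2(C)C(=O)OC3)[C@@]1(O)CC[C@](CO)(CCO[Si](c4ccccc4)(c5ccccc5)C(C)(C)C)O | intermediate
30 | 16-O-tosylate of triol 29 | C[C@@H]1C[C@@H](O[Si](C)(C)C(C)(C)C)[C@@H]2[C@]3(CCC[C@]2(C)C(=O)OC3)[C@@]1(O)CC[C@](COS(=O)(=O)c4ccc(C)cc4)(CCO[Si](c5ccccc5)(c6ccccc6)C(C)(C)C)O | intermediate
31 | (13R)-13,16-epoxide with free 9α-hydroxyl | C[C@@H]1C[C@@H](O[Si](C)(C)C(C)(C)C)[C@@H]2[C@]3(CCC[C@]2(C)C(=O)OC3)[C@@]1(O)CC[C@@]4(CCO[Si](c5ccccc5)(c6ccccc6)C(C)(C)C)CO4 | intermediate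
32 | 9α,13-epoxy-16-ol (13S): 6β-OTBS, 19,20-lactone, 15-OTBDPS | C[C@@H]1C[C@@H](O[Si](C)(C)C(C)(C)C)[C@@H]2[C@]3(CCC[C@]2(C)C(=O)OC3)[C@@]12CC[C@@](CO)(CCO[Si](c4ccccc4)(c5ccccc5)C(C)(C)C)O2 | intermediate
33 | 9α,13-epoxy-16-oic acid (13S): 6β-OTBS, 19,20-lactone, 15-OTBDPS | C[C@@H]1C[C@@H](O[Si](C)(C)C(C)(C)C)[C@@H]2[C@]3(CCC[C@]2(C)C(=O)OC3)[C@@]12CC[C@@](C(=O)O)(CCO[Si](c4ccccc4)(c5ccccc5)C(C)(C)C)O2 | intermediate
34 | 6β,15-dihydroxy-9α,13-epoxy-16-oic acid 19,20-lactone (13S) | C[C@@H]1C[C@@H](O)[C@@H]2[C@]3(CCC[C@]2(C)C(=O)OC3)[C@@]12CC[C@@](C(=O)O)(CCO)O2 | intermediate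
35 | CNP0393616.1 (4S,5R,6R,8R,9R,10S,13S) | C[C@@H]1C[C@@H](O)[C@@H]2[C@]3(CCC[C@]2(C)C(=O)OC3)[C@@]12CC[C@@]1(CCOC1=O)O2 | target

## Step count and risks

Total step count: 24. Longest linear sequence: 18 steps (steps 1–12 and 19–24, from citraconic anhydride).

Steps most likely to fail:

**Step 10 (Stetter ring closure).** Addition of the carbene to the neopentyl-type aldehyde may be too slow, so that the catalyst is consumed in unproductive adducts or the enone reacts otherwise before C9 becomes nucleophilic. Fallback: ring B is closed reductively from 15. SmI2 (2.2 equiv) with t-BuOH in THF at −78 °C should couple C9 with C8 by ketyl–olefin cyclization and give the 9-hydroxy-6-ketone F1 as a mixture of C9 carbinol epimers. Dess–Martin oxidation followed by DBU equilibration at C8 brings the route back at 16.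

**Step 19 (addition to the C9 ketone).** Facial selectivity may be poor or reversed (axial entry of the chain), or the organolithium may enolize the ketone toward C8. Fallback: from 18, dimethylsulfoxonium methylide (Me3S(O)I, NaH, DMSO), which adds reversibly and places the new carbon equatorially, should give the spiro-epoxide F2 with O9 axial (α) and C11 equatorial (β). Opening at C11 with the Grignard reagent from 2-(bromomethyl)-4-(tert-butyldiphenylsilyloxy)but-1-ene and CuI (cat.) gives the tertiary alcohol with a C13=C16 methylidene group F3. mCPBA gives the epoxide F4 as a mixture at C13, and camphorsulfonic acid closes the tetrahydrofuran to 32 together with its C13 epimer F5. The two are separated by chromatography, and the route continues at 32. Control of C13 by the reagent is given up in this path.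

**Step 8 (propenyllithium on the bis-lactone).** A second addition to the new enone, or attack at the δ-lactone, may compete. Fallback: from 10, TBSCl and imidazole give the silyl ether F6. Cp2Zr(H)Cl reduces the tertiary amide, not the lactone, to the C6 aldehyde F7. CrCl2 with NiCl2 (cat.) and (E)-1-iodoprop-1-ene in DMF adds the propenyl group to the aldehyde only and gives the allylic alcohol F8 (C6 epimers). Dess–Martin oxidation gives the enone F9, and HF·pyridine removes the silyl group to rejoin the route at 14.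

## Further compounds

F1 | step 10 | 9-hydroxy-6-keto 19,20-lactone (4S,5R,8R,10S; C9 carbinol epimers) | C[C@@H]1CC(=O)[C@@H]2[C@]3(CCC[C@]2(C)C(=O)OC3)C1O
F2 | step 19 | 9α,11-epoxide (spiro-oxirane at C9) of the 6β-OTBS lactone | C[C@@H]1C[C@@H](O[Si](C)(C)C(C)(C)C)[C@@H]2[C@]3(CCC[C@]2(C)C(=O)OC3)[C@@]14CO4
F3 | step 19 | 9α-hydroxy compound with C13=C16 methylidene side chain and 15-OTBDPS | C[C@@H]1C[C@@H](O[Si](C)(C)C(C)(C)C)[C@@H]2[C@]3(CCC[C@]2(C)C(=O)OC3)[C@@]1(O)CCC(=C)CCO[Si](c4ccccc4)(c5ccccc5)C(C)(C)C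
F4 | step 19 | 13,16-epoxide with free 9α-hydroxyl (mixture at C13) | C[C@@H]1C[C@@H](O[Si](C)(C)C(C)(C)C)[C@@H]2[C@]3(CCC[C@]2(C)C(=O)OC3)[C@@]1(O)CCC4(CCO[Si](c5ccccc5)(c6ccccc6)C(C)(C)C)CO4
F5 | step 19 | 13-epimer (13R) of compound 32 | C[C@@H]1C[C@@H](O[Si](C)(C)C(C)(C)C)[C@@H]2[C@]3(CCC[C@]2(C)C(=O)OC3)[C@@]12CC[C@](CO)(CCO[Si](c4ccccc4)(c5ccccc5)C(C)(C)C)O2
F6 | step 8 | tert-butyldimethylsilyl ether of compound 10 | COC[C@@H]1CCCN1C(=O)[C@@H]2[C@@]3(CO[Si](C)(C)C(C)(C)C)CCC[C@]2(C)C(=O)OC3
F7 | step 8 | C6 aldehyde: 5-[(tert-butyldimethylsilyloxy)methyl]-1-methyl-2-oxo-3-oxabicyclo[3.3.1]nonane-9-carbaldehyde | O=C[C@@H]1[C@@]2(CO[Si](C)(C)C(C)(C)C)CCC[C@]1(C)C(=O)OC2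
F8 | step 8 | (E)-allylic alcohol at C6 (carbinol epimers) | C/C=C/C(O)[C@@H]1[C@@]2(CO[Si](C)(C)C(C)(C)C)CCC[C@]1(C)C(=O)OC2
F9 | step 8 | tert-butyldimethylsilyl ether of compound 14 | C/C=C/C(=O)[C@@H]1[C@@]2(CO[Si](C)(C)C(C)(C)C)CCC[C@]1(C)C(=O)OC2
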